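The readings are simulated from invented constants, and the scatter is random.

Early times are where I start, with the flasks, the readings and the questions before me.

| flask | substrate | remark | time |
|---|---|---|---|
| Monday's | 0.21 M | run made earlier |  |
| oak | 0.43 M |  | 30 min |
| birch | 0.43 M |  | 40 min |
| ash | 0.43 M |  | 50 min |

Monday's run (percent of the substrate charged)

| time / min | substrate / % | isomer of the product / % | target / % |
|---|---|---|---|
| 1.50 | 93.0 | 0.3 | 7.2 |
| 3.00 | 87.1 | 0 | 11.5 |
| 5.00 | 79.9 | 0.7 | 17.9 |
| 6.00 | 77.5 | 0.5 | 19.1 |
| 8.00 | 72.4 | 2.3 | 24.0 |
| 10.0 | 72.3 | 4.5 | 24.8 |

(standard deviation of a reading: 1 percentage point)

- which of these there is most of at the end, counted by the substrate in it, oak (target / substrate / isomer of the product)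
- which of these there is most of at the end, counted by the substrate in it, birch (target / substrate / isomer of the product)
- which of these there is most of at the end, counted by the substrate in it, ash (target / substrate / isomer of the product)
- final amount of the leader among these, as a percentage of the substrate charged, in oak
- final amount of the leader among these, as a percentage of the substrate charged, in birch
- final amount of the leader among these, as a percentage of the substrate charged, in ash



At early times nothing seems to push back on Monday's substrate, so I integrate a plain first-order loss, in which the substrate share falls as exp(−k·time). The first reading gives

k = ln(charged/left)/time = 0.0484 min⁻¹.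

Carried to 10.0 min, this leaves 61.6%, but the reading is 72.3%, more, so something runs backward. Between the last two readings the substrate moves by 0.1 percentage points, less than the scatter of 1 point, so this pair cannot show whether the fall has stopped or only slowed, and taking the last reading as near a stall is a wager.

I wager, since a single charge cannot show it, that each substrate gives target plus a released group and that the two recombine. The charge then matters, and the number to carry is the stall quotient, the charge times the reacted share times the target share over the substrate share, which is the usual reaction quotient. Monday's last reading gives

stall quotient = 0.0200 M.

For 0.43 M of substrate I set a = quotient/charge = 0.0464. If all the reacted substrate stands as target,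

reacted share = (√(a·a + 4a) − a)/2 = 19.3%,

which leaves 80.7% substrate.

The weak link is the isomer, which climbs from 2.3% to 4.5% at the end of Monday's run. Isomer counts as reacted but not as target, so I let it grow level with the target, which puts a factor 2 into a:

a = 0.0928, reacted share = 26.2%, substrate = 73.8%.

I commit to substrate leading near that figure in oak, birch and ash, above everything reacted.

The forecast also names substrate, substrate and substrate as leaders but, expecting “a slow drain from target to isomer”, gives 58%, 52% and 47%, lower than my figure.

Oak gives 72.3%, birch 71.6% and ash 71.2%, with substrate, substrate and substrate leading, and my 73.8% stands 1.5 points above oak.

    target ⇌ isomer of the product (K = 0.580, k = 0.0260 min⁻¹)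
    substrate ⇌ target + released group (K = 0.0330 M, k = 0.0490 min⁻¹)

In birch the slowest mode of the whole flask has a half-life of 12.6 min at 40.0 min, shorter than the 40 min it stands, and half the turnover of the step from substrate to target and released group is done by 3.51 min. The stall quotient from birch's state at 40.0 min is 0.0325 M, above Monday's reading, and in the neighbouring flask charged with 1.7 M of substrate it is 0.0328 M.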